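(Readings and results were computed on assumed constants; scatter was added.)

One percentage point of target costs this flask n points of substrate and n of partner. I call n the spend: one if target is the sole product, two in the symmetric case of an unseen path as fast as target's.

- Monday's: substrate 0.50 M; partner 0.80 equiv; the very flask that is asked about, followed so far
- flask: substrate 0.50 M; partner 0.800 equiv; time 15 min

- Monday's (time / min: target / %, crystals / %): 0.500: 2.6, 0; 1.00: 5.8, 0; 2.50: 13.0, 0.1; 6.00: 21.2, 1.3

(each reading ± 0.5 percentage points)

- target is meant together with its crystals
- solid, in amounts per volume of the solution: crystals

* amount of target and crystals together at 15 min, in percent of the substrate charged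
* concentration of target in solution at 15 min, in percent of saturation

I count y as target plus crystals. For second-order spending, u = n·y obeys ln[r(1 − u)/(r − u)] = k·c·(1 − r)·t, with r the equivalents of partner, c the substrate concentration, t the time and k the second-order constant, which is the step-growth law with stoichiometric imbalance. So with the right spend k must hold level along Monday's run. A spend of one gives 0.154 /M/min at 2.50 min and 0.126 /M/min at 6.00 min, a sag. A spend of two gives 0.372 /M/min and 0.381 /M/min, nearly level. I therefore take the spend as two and keep the later value, a reading with the scatter of Monday's run, as k_s, the spending constant, the second-order constant for substrate and partner used by target's path and its twin together.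

Time first: k_s gives y = 31.8% at 15 min and 36.6% at 30.0 min, so the later stretch adds 4.8 percentage points. Partner next: it is charged below the substrate, which makes it the limiting reagent, and at a spend of exactly two its charge allows y up to 40.0%. Substrate last: at fixed r, c multiplies the exponent, so a richer charge runs the same curve sooner. Saturation I cannot place: the last crystal reading stands 2.60 standard deviations above zero.

The forecast says 34% and 180%, on the view that “Crystallisation drains dissolved product and pulls the equilibrium forward”, while I say 31.8% and give no figure for saturation.

The flask gives 31.7% and 37.7%.

    substrate + partner → target (k = 0.177 /M/min)
    substrate + partner → isomer of the product (k = 0.00193 /M/min)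
    substrate + partner → second isomer (k = 0.166 /M/min)
    crystals ⇌ target, rate k4*(cs4 - [target]) while solid is left; crystals form when [target] > cs4 (solubility = 0.420 M, k = 10.9 /min)

In the flask at 15.0 min target stands at 31.7% beside 29.7% of second isomer and 0.346% of isomer of the product, a spend of 1.95. Put 0.85 M of substrate, same equivalents and time, through k_s = 0.381 /M/min: the law gives 35.7%, and that neighbour holds 36.0%.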